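**Retrosynthetic overview**
1. Last come the acetate, the (E)-ene-diol chain and the tertiary carbinol: selective acetylation ⇐ cross-metathesis with 2-methylbut-3-en-2-ol ⇐ Felkin allylation of a C1 acetyl group.
2. Ring methylidene ⇐ C6 ketone; the cis C8a–H/C1–H pair ⇐ syn hydrogenation of a hydroazulene dienedione anti to the angular methyl.
3. Dienedione ⇐ retro-oxa-Michael opening of an 11-oxatricyclo[5.3.1.0^{1,5}]undecenone; the bridging oxygen stays on C5 and becomes the acetate oxygen.
4. Key step: an intramolecular oxidopyrylium–alkene [5+2] cycloaddition forms the cyclopentane, the cycloheptenone and the oxa bridge in one operation and sets the quaternary methyl anti to the bridge.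
5. Ring order: furan (one stereocentre by Cu-catalysed allylic alkylation) → pyranone (Achmatowicz) → five-ring, seven-ring and bridge together → bridge opened.

Assumption: in step 3 the ligand antipode is the one that gives the (S)-branched product (sense taken by analogy with cinnamyl chlorides); locants C1–C8a are the azulene numbering of the target.

**Step 1**
Reactants: 1 (2E)-3-(furan-2-yl)prop-2-enal
Product: 2 (2E)-3-(furan-2-yl)prop-2-en-1-ol
Conditions: NaBH4, MeOH, 0 °C
Reagents that add atoms: none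
Why: Borohydride 1,2-reduction of the enal leaves the furan and the E-alkene untouched; no stereocentre is formed.

**Step 2**
Reactants: 2 (2E)-3-(furan-2-yl)prop-2-en-1-ol
Product: 3 2-[(1E)-3-chloroprop-1-en-1-yl]furan
Conditions: NCS, Me2S, CH2Cl2, −20 → 0 °C; used crude
Reagents that add atoms: N-chlorosuccinimide, O=C1CCC(=O)N1Cl
Why: Corey–Kim chlorination turns the allylic alcohol into the primary allylic chloride through the alkoxysulfonium salt, without allylic transposition and without acid that would harm the furan.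

**Step 3**
Reactants: 3 2-[(1E)-3-chloroprop-1-en-1-yl]furan; 4 4-bromo-2-methylbut-1-ene
Product: 6 2-[(3S)-6-methylhepta-1,6-dien-3-yl]furan, via Grignard reagent 5 (not isolated)
Conditions: 4, Mg, Et2O; then 3, CuTC (3 mol %), chiral BINOL phosphoramidite (3.3 mol %), CH2Cl2, −78 °C, slow addition
Reagents that add atoms: none
Why: Copper-catalysed asymmetric allylic alkylation (SN2′) of the cinnamyl-type chloride with the primary Grignard reagent gives the branched product, and the chiral Cu–phosphoramidite complex selects the alkene face to set the (S)-centre.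

**Step 4**
Reactants: 6 2-[(3S)-6-methylhepta-1,6-dien-3-yl]furan
Product: 8 {5-[(3S)-6-methylhepta-1,6-dien-3-yl]furan-2-yl}methanol, via 5-lithiofuran 7 (not isolated)
Conditions: n-BuLi, THF, −78 → −20 °C; then (CH2O)n, −78 °C → rt
Reagents that add atoms: formaldehyde, C=O
Why: Oxygen-directed α-lithiation of the 2-alkylfuran at C5 (kept cold so the allylic/furfurylic C–H is not touched) followed by hydroxymethylation; the stereocentre is not involved.

**Step 5**
Reactants: 8 {5-[(3S)-6-methylhepta-1,6-dien-3-yl]furan-2-yl}methanol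
Product: 9 6-hydroxy-6-[(3S)-6-methylhepta-1,6-dien-3-yl]-2H-pyran-3(6H)-one
Conditions: VO(acac)2 (5 mol %), t-BuOOH, CH2Cl2, 0 °C → rt
Reagents that add atoms: tert-butyl hydroperoxide, CC(C)(C)OO
Why: Achmatowicz rearrangement, in which the vanadium alkoxide of the furfuryl alcohol delivers oxygen to the furan only (the isolated alkenes are inert) and the ene-dione closes to the pyranone hemiketal.

**Step 6**
Reactants: 9 6-hydroxy-6-[(3S)-6-methylhepta-1,6-dien-3-yl]-2H-pyran-3(6H)-one
Product: 12 (1R,2S,5R,7S)-2-ethenyl-5-methyl-11-oxatricyclo[5.3.1.0^{1,5}]undec-9-en-8-one, via pyranyl mesylate 10 (not isolated), via oxidopyrylium ylide 11 (not isolated)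
Conditions: MsCl, i-Pr2NEt, MeCN (0.01 M), 0 → 60 °C; minor facial isomer removed by chromatography
Reagents that add atoms: none
Why: Intramolecular oxidopyrylium–alkene [5+2] cycloaddition, in which the three-atom tether allows only the fused mode with the tether exo, so the new quaternary methyl (C5) ends anti to the oxygen bridge across C1 and C7, while the (S)-allylic centre selects the pyrylium face (its C–H eclipsing the ring C–H, vinyl on the ring-oxygen side, alkene attacking anti to the vinyl) to give the (1R,5R,7S) array.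

**Step 7**
Reactants: 12 (1R,2S,5R,7S)-2-ethenyl-5-methyl-11-oxatricyclo[5.3.1.0^{1,5}]undec-9-en-8-one
Product: 13 (1R,2R,5R,7S)-2-acetyl-5-methyl-11-oxatricyclo[5.3.1.0^{1,5}]undec-9-en-8-one
Conditions: PdCl2 (10 mol %), CuCl, O2 (1 atm), DMF/H2O 7:1, rt
Reagents that add atoms: water, O
Why: Tsuji–Wacker oxidation is selective for the monosubstituted terminal alkene (Markovnikov hydroxypalladation) and leaves the electron-poor bridged enone alone; the C2 centre is kept but becomes irrelevant in step 8.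

**Step 8**
Reactants: 13 (1R,2R,5R,7S)-2-acetyl-5-methyl-11-oxatricyclo[5.3.1.0^{1,5}]undec-9-en-8-one
Product: 14 (3aR,5S)-1-acetyl-5-hydroxy-3a-methyl-3,3a,4,5-tetrahydroazulen-6(2H)-one
Conditions: DBU (0.3 equiv), CH2Cl2, 0 °C → rt, Ar
Reagents that add atoms: none
Why: E1cB (retro-oxa-Michael) elimination, in which the enolate of the new ketone expels the β-alkoxide, so only the C1–O bond of the strained bridge breaks and the former bridge oxygen remains as the (5S)-hydroxyl; C3a and C5 are untouched.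

**Step 9**
Reactants: 14 (3aR,5S)-1-acetyl-5-hydroxy-3a-methyl-3,3a,4,5-tetrahydroazulen-6(2H)-one
Product: 15 (1S,3aR,5S,8aS)-1-acetyl-5-hydroxy-3a-methyloctahydroazulen-6(1H)-one
Conditions: H2 (4 atm), 10 % Pd/C, EtOAc, rt
Reagents that add atoms: none
Why: Heterogeneous catalytic hydrogenation adds H2 syn to both conjugated C=C bonds from the face opposite the angular methyl (the face of the C5 hydroxyl), as in the hydrogenation of Δ14-steroids, which sets C8a–H and C1–H cis to each other and trans to the methyl (trans ring fusion, acetyl β).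

**Step 10**
Reactants: 15 (1S,3aR,5S,8aS)-1-acetyl-5-hydroxy-3a-methyloctahydroazulen-6(1H)-one
Product: 16 1-[(1S,3aR,5S,8aS)-5-hydroxy-3a-methyl-6-methylidenedecahydroazulen-1-yl]ethan-1-one
Conditions: Zn, CH2Br2, TiCl4, THF/CH2Cl2, 0 °C → rt (about 2.2 equiv, monitored)
Reagents that add atoms: dibromomethane, BrCBr
Why: Takai–Lombardo methylenation is non-basic (no epimerisation at C1 or C5) and is steered to the ring ketone, which is chelated through the neighbouring titanium alkoxide and is less hindered than the acetyl group flanked by the cis C8 methylene and the angular methyl.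

**Step 11**
Reactants: 16 1-[(1S,3aR,5S,8aS)-5-hydroxy-3a-methyl-6-methylidenedecahydroazulen-1-yl]ethan-1-one
Product: 17 (2S)-2-[(1S,3aR,5S,8aS)-5-hydroxy-3a-methyl-6-methylidenedecahydroazulen-1-yl]pent-4-en-2-ol
Conditions: allylMgBr (3 equiv), Et2O/THF, −78 °C
Reagents that add atoms: allylmagnesium bromide, C=CC[Mg]Br
Why: Felkin–Anh-controlled Grignard addition: with the ring-fusion carbon C8a anti to the nucleophile and attack past the C1–H, allyl adds to the face that gives the (2S)-carbinol, the same sense as Grignard additions to 20-oxopregnanes; the first equivalent only deprotonates the C5 hydroxyl.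

**Step 12**
Reactants: 17 (2S)-2-[(1S,3aR,5S,8aS)-5-hydroxy-3a-methyl-6-methylidenedecahydroazulen-1-yl]pent-4-en-2-ol; 18 2-methylbut-3-en-2-ol
Product: 19 (2S,4E)-2-[(1S,3aR,5S,8aS)-5-hydroxy-3a-methyl-6-methylidenedecahydroazulen-1-yl]-6-methylhept-4-ene-2,6-diol
Conditions: 18 (10 equiv), Grubbs II (5 mol %), CH2Cl2, 40 °C
Reagents that add atoms: none
Why: Olefin cross-metathesis of the terminal allyl group with the tertiary allylic alcohol partner is E-selective, and the 1,1-disubstituted ring methylidene does not take part.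

**Step 13**
Reactants: 19 (2S,4E)-2-[(1S,3aR,5S,8aS)-5-hydroxy-3a-methyl-6-methylidenedecahydroazulen-1-yl]-6-methylhept-4-ene-2,6-diol
Product: 20 (1S,3aR,5S,8aS)-1-[(2S,4E)-2,6-dihydroxy-6-methylhept-4-en-2-yl]-3a-methyl-6-methylidenedecahydroazulen-5-yl acetate
Conditions: Ac2O (1.3 equiv), pyridine, DMAP (5 mol %), CH2Cl2, 0 °C
Reagents that add atoms: acetic anhydride, CC(=O)OC(C)=O
Why: DMAP-catalysed acylation picks the single secondary allylic hydroxyl; the two tertiary hydroxyls do not react under these conditions.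

**Compound list**
1 | (2E)-3-(furan-2-yl)prop-2-enal | O=C/C=C/c1ccco1 | starting material
2 | (2E)-3-(furan-2-yl)prop-2-en-1-ol | OC/C=C/c1ccco1 | intermediate
3 | 2-[(1E)-3-chloroprop-1-en-1-yl]furan | ClC/C=C/c1ccco1 | intermediate
4 | 4-bromo-2-methylbut-1-ene | C=C(C)CCBr | starting material
5 | (3-methylbut-3-en-1-yl)magnesium bromide | C=C(C)CC[Mg]Br | intermediate
6 | 2-[(3S)-6-methylhepta-1,6-dien-3-yl]furan | C=C[C@H](CCC(C)=C)c1ccco1 | intermediate
7 | {5-[(3S)-6-methylhepta-1,6-dien-3-yl]furan-2-yl}lithium | C=C[C@H](CCC(C)=C)c1ccc([Li])o1 | intermediate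
8 | {5-[(3S)-6-methylhepta-1,6-dien-3-yl]furan-2-yl}methanol | C=C[C@H](CCC(C)=C)c1ccc(CO)o1 | intermediate
9 | 6-hydroxy-6-[(3S)-6-methylhepta-1,6-dien-3-yl]-2H-pyran-3(6H)-one (both configurations at the hemiketal carbon) | C=C[C@H](CCC(C)=C)C1(O)C=CC(=O)CO1 | intermediate
10 | 2-[(3S)-6-methylhepta-1,6-dien-3-yl]-5-oxo-5,6-dihydro-2H-pyran-2-yl methanesulfonate | C=C[C@H](CCC(C)=C)C1(OS(C)(=O)=O)C=CC(=O)CO1 | intermediate
11 | 6-[(3S)-6-methylhepta-1,6-dien-3-yl]pyrylium-3-olate | C=C[C@H](CCC(C)=C)c1ccc([O-])c[o+]1 | intermediate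
12 | (1R,2S,5R,7S)-2-ethenyl-5-methyl-11-oxatricyclo[5.3.1.0^{1,5}]undec-9-en-8-one | C=C[C@@H]1CC[C@]2(C)C[C@@H]3O[C@]12C=CC3=O | intermediate
13 | (1R,2R,5R,7S)-2-acetyl-5-methyl-11-oxatricyclo[5.3.1.0^{1,5}]undec-9-en-8-one | CC(=O)[C@@H]1CC[C@]2(C)C[C@@H]3O[C@]12C=CC3=O | intermediate
14 | (3aR,5S)-1-acetyl-5-hydroxy-3a-methyl-3,3a,4,5-tetrahydroazulen-6(2H)-one | CC(=O)C1=C2C=CC(=O)[C@@H](O)C[C@@]2(C)CC1 | intermediate
15 | (1S,3aR,5S,8aS)-1-acetyl-5-hydroxy-3a-methyloctahydroazulen-6(1H)-one | O=C1CC[C@H]2[C@@H](C(C)=O)CC[C@]2(C)C[C@@H]1O | intermediate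
16 | 1-[(1S,3aR,5S,8aS)-5-hydroxy-3a-methyl-6-methylidenedecahydroazulen-1-yl]ethan-1-one | C=C1CC[C@H]2[C@@H](C(C)=O)CC[C@]2(C)C[C@@H]1O | intermediate
17 | (2S)-2-[(1S,3aR,5S,8aS)-5-hydroxy-3a-methyl-6-methylidenedecahydroazulen-1-yl]pent-4-en-2-ol | C=C1CC[C@H]2[C@@H]([C@@](C)(O)CC=C)CC[C@]2(C)C[C@@H]1O | intermediate
18 | 2-methylbut-3-en-2-ol | C=CC(C)(C)O | starting material
19 | (2S,4E)-2-[(1S,3aR,5S,8aS)-5-hydroxy-3a-methyl-6-methylidenedecahydroazulen-1-yl]-6-methylhept-4-ene-2,6-diol | C=C1CC[C@H]2[C@@H]([C@@](C)(O)C/C=C/C(C)(C)O)CC[C@]2(C)C[C@@H]1O | intermediate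
20 | (1S,3aR,5S,8aS)-1-[(2S,4E)-2,6-dihydroxy-6-methylhept-4-en-2-yl]-3a-methyl-6-methylidenedecahydroazulen-5-yl acetate | C=C1CC[C@H]2[C@@H]([C@@](C)(O)C/C=C/C(C)(C)O)CC[C@]2(C)C[C@@H]1OC(C)=O | target

**Step count and risks**
Total: 13 steps. Longest linear sequence: 13 steps (1 → 20); the Grignard reagent from 4 is made and used inside step 3.

Most likely to fail:

Step 6. The face selection rests on one allylic stereocentre, and the amine base can deprotonate the pyrylium at that centre, which would erode the ee. The fallback sets out from 9 and moves the control to a catalyst. 9 is acylated with 4-(methylsulfanyl)benzoyl chloride (Et3N, DMAP) to give 2-[(3S)-6-methylhepta-1,6-dien-3-yl]-5-oxo-5,6-dihydro-2H-pyran-2-yl 4-(methylsulfanyl)benzoate F1. F1 is then cyclised with a chiral primary aminothiourea and an achiral bis-aryl thiourea (AcOH, toluene, 40 °C). The amine condenses with the ketone to an aminopyrylium whose face is set by the catalyst while the thiourea binds the leaving carboxylate, so no free base meets the ylide. Hydrolysis of the adduct returns the route at 12.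

Step 9. A tetrasubstituted, doubly conjugated alkene must be saturated with two new centres, and 1,4-addition or alkene migration could scramble C1. The fallback sets out from 14 and sets the centres by electron transfer instead of surface hydrogenation. Wilkinson's catalyst and H2 saturate only the disubstituted C7=C8 bond to give (3aR,5S)-1-acetyl-5-hydroxy-3a-methyl-3,3a,4,5,7,8-hexahydroazulen-6(2H)-one F2. Lombardo methylenation of its only saturated ketone (the acetyl is now a hindered tetrasubstituted enone) gives 1-[(3aR,5S)-5-hydroxy-3a-methyl-6-methylidene-2,3,3a,4,5,6,7,8-octahydroazulen-1-yl]ethan-1-one F3. Li/NH3 with t-BuOH, then NH4Cl, reduces the enone: C8a is protonated anti to the methyl and the enolate is protonated at C1 from the same open face. The route is rejoined at 16; 15 and step 10 are bypassed.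

Step 10. Two ketones compete and the selectivity for the ring ketone is a judgment. The fallback sets out from 12, where only one ketone exists, and masks the methylidene before the second ketone is unveiled. Me3SiCH2Li/CeCl3 adds to 12 to give (1R,2S,5R,7S)-2-ethenyl-5-methyl-8-[(trimethylsilyl)methyl]-11-oxatricyclo[5.3.1.0^{1,5}]undec-9-en-8-ol F4. Wacker oxidation as in step 7 gives 1-[(1R,2R,5R,7S)-8-hydroxy-5-methyl-8-[(trimethylsilyl)methyl]-11-oxatricyclo[5.3.1.0^{1,5}]undec-9-en-2-yl]ethan-1-one F5. DBU opens the bridge to 1-[(3aR,5S)-5,6-dihydroxy-3a-methyl-6-[(trimethylsilyl)methyl]-2,3,3a,4,5,6-hexahydroazulen-1-yl]ethan-1-one F6. Hydrogenation as in step 9 gives 1-[(1S,3aR,5S,8aS)-5,6-dihydroxy-3a-methyl-6-[(trimethylsilyl)methyl]decahydroazulen-1-yl]ethan-1-one F7. Aqueous HF in MeCN then effects the Peterson elimination, and the route is rejoined at 16.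

**Further compounds**
F1 | step 6 | 2-[(3S)-6-methylhepta-1,6-dien-3-yl]-5-oxo-5,6-dihydro-2H-pyran-2-yl 4-(methylsulfanyl)benzoate | C=C[C@H](CCC(C)=C)C1(OC(=O)c2ccc(SC)cc2)C=CC(=O)CO1
F2 | step 9 | (3aR,5S)-1-acetyl-5-hydroxy-3a-methyl-3,3a,4,5,7,8-hexahydroazulen-6(2H)-one | CC(=O)C1=C2CCC(=O)[C@@H](O)C[C@@]2(C)CC1
F3 | step 9 | 1-[(3aR,5S)-5-hydroxy-3a-methyl-6-methylidene-2,3,3a,4,5,6,7,8-octahydroazulen-1-yl]ethan-1-one | CC(=O)C1=C2CCC(=C)[C@@H](O)C[C@@]2(C)CC1
F4 | step 10 | (1R,2S,5R,7S)-2-ethenyl-5-methyl-8-[(trimethylsilyl)methyl]-11-oxatricyclo[5.3.1.0^{1,5}]undec-9-en-8-ol | C=C[C@@H]1CC[C@]2(C)C[C@@H]3O[C@]12C=CC3(O)C[Si](C)(C)C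
F5 | step 10 | 1-[(1R,2R,5R,7S)-8-hydroxy-5-methyl-8-[(trimethylsilyl)methyl]-11-oxatricyclo[5.3.1.0^{1,5}]undec-9-en-2-yl]ethan-1-one | CC(=O)[C@@H]1CC[C@]2(C)C[C@@H]3O[C@]12C=CC3(O)C[Si](C)(C)C
F6 | step 10 | 1-[(3aR,5S)-5,6-dihydroxy-3a-methyl-6-[(trimethylsilyl)methyl]-2,3,3a,4,5,6-hexahydroazulen-1-yl]ethan-1-one | CC(=O)C1=C2C=CC(O)(C[Si](C)(C)C)[C@@H](O)C[C@@]2(C)CC1
F7 | step 10 | 1-[(1S,3aR,5S,8aS)-5,6-dihydroxy-3a-methyl-6-[(trimethylsilyl)methyl]decahydroazulen-1-yl]ethan-1-one | C[Si](C)(C)CC1(O)CC[C@H]2[C@@H](C(C)=O)CC[C@]2(C)C[C@@H]1O
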